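**Remark on the chemistry:** the stereodescriptors of the structure are read as (3S,4S), 3,4-trans, for both lactones, and the route is planned for exactly this enantiomer. Lactone atoms are numbered O1, C2 (carbonyl), C3, C4, C5. Ring A is the 3-methoxy-4-aryloxyphenyl ring and ring B the phenolic 3-aryloxy-4-hydroxy-5-methoxyphenyl ring.

## The problem

The target is an unsymmetrical "dimer": two trans-3,4-dibenzyl-γ-butyrolactones whose C3 benzyl groups are ring A and ring B of one diaryl ether, while each C4 carries the same 3,4-dimethoxybenzyl group. No rings are fused; the task is to build two identical stereodiads at the ends of a non-symmetrical tether. There are four stereocentres, all S. Within each lactone C4 can control C3, because C3 is α to the carbonyl, is epimerisable, and prefers the trans arrangement. The two lactones are too far apart to influence each other, so each C4 must come from an enantiopure source, and the optical purity of that source decides the stereochemical purity of the product, since diastereomers differing only in one remote half would hardly be separable. The free phenol of ring B (ortho to the diaryl ether oxygen, para to a benzylic carbon) must stay masked through all base and alkylation chemistry. The lactones are sensitive to hydroxide and hard nucleophiles, and the electron-rich benzylic halides needed for any alkylation are prone to solvolysis. The diaryl ether joins a hindered ring B oxygen to a ring A carbon para to a former carbonyl, so it is best made early, on simple aldehydes. The enabling feature is that in each lactone C3 is both the α-carbon of C2 and the attachment point of a diaryl ether CH2, while C4 carries an aryl–CH2 group. C3 therefore maps onto the malonate carbon, and the C4 benzylic CH2 onto the cyclopropane methylene, of a 2-oxo-3-oxabicyclo[3.1.0]hexane-1-carboxylate, and the shared dimethoxybenzyl group allows the same event to be run twice on one bis-electrophile.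

## Retrosynthesis

**Target 19 to benzyl ether 18.** The ring B phenol is masked as its benzyl ether. Only the O–CH2Ph bond is cut. Benzyl is chosen over silyl or acetal groups because it survives Grignard reagents, enolates, bromination and hot chloride, and leaves under neutral hydrogenolysis that touches neither lactone. The forward step only has to spare the diaryl ether and the lactones.

**18 to bis(ester) 17.** An ethoxycarbonyl group is placed back on both C3 atoms. This turns each C3 into a malonate-type carbon and removes the need to control C3 early. The forward dealkoxycarbonylation must work at two quaternary centres and must end under thermodynamic control so that fixed (S)-C4 dictates trans.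

**17 to lactone 5 (two molecules), Grignard reagent 13 (two molecules) and dibromide 11.** Four bonds are cut: both (3,4-dimethoxyphenyl)–CH2 bonds and both C3–CH2 bonds to rings A and B. A neighbouring cut, alkylation of a preformed 4-benzyl lactone enolate, would need the dimethoxybenzyl lactone to be made first by a separate sequence. Conjugate addition to a butenolide would need a benzylic copper nucleophile, which is awkward. The cyclopropane moves the nucleophile back by one carbon to a plain aryl Grignard reagent and delivers the enolate for the second bond in the same flask. Five small molecules replace one large one. The forward reaction must open the cyclopropane at its CH2 only and must C-benzylate a magnesium enolate twice.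

**5 to diethyl malonate 1 and (S)-epichlorohydrin 2.** The cyclopropane C–C bonds to the malonate carbon and the lactone C–O bond are cut. This is a one-step construction from two commodity chemicals that fixes the only stereocentre that has to be bought. The forward reaction must proceed by the epoxide-first pathway so that the (S)-centre of 2 becomes C5 (S) of 5.

**11 to diol 10 to dialdehyde 9, then 9 to phenol 7 and fluoroarene 8, and 7 to 5-hydroxyvanillin 6.** The benzylic C–Br bonds go back to C–OH and then to CHO. The diaryl ether C–O bond is cut on the ring A side, because only ring A has a position para to a formyl group that activates a fluoride for addition–elimination; the ring B oxygen is meta to its formyl group and can only be the nucleophile. 7 comes from 6 by benzylation of the more acidic 4-OH. All of this is done on cheap achiral aldehydes, where a poor step costs little.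

**13 to 4-bromoveratrole 12.** Magnesium insertion. Preparing the reagent allows it to be titrated, which the key step needs.

## Roads not taken

**Alternative 1:** Double Still–Wittig rearrangement. The cut is the C4–C5 bond of each lactone. The bis(tributylstannylmethyl) ether A1 of an (R,R)-bis[(Z)-allylic] diol is treated with C4H9Li; tin–lithium exchange triggers two [2,3]-shifts and gives the bis(homoallylic alcohol) A2 with both C4 centres and two (E)-styrenes.
- Merits: suprafacial 1,3-chirality transfer is dependable, (Z)-allylic ethers give clean (E)-products, and the absolute configuration comes from a catalyst acting on dialdehyde 9, so either enantiomeric series is equally accessible. It also needs no labile benzylic dihalide.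
- Weak points: A1 requires two enantioselective alkynylations, a double semi-hydrogenation and a double O-stannylmethylation before the key step, and uses stoichiometric tin at low temperature. Its carbinol carbons are benzylic and allylic, so [1,2]-shift and elimination compete. A2 still lacks C2 and the C3 stereocentre: each styrene must be hydroalkoxycarbonylated (CO, Pd(OAc)2, phosphine) at the non-benzylic carbon, against the usual benzylic preference, and with trans control, twice.
- Comparison: the chosen plan has no answer to the catalyst-controlled flexibility of A2, but it sets C4 from a cheap chiral pool reagent available in both forms, forms the C3–CH2 bond in the key step itself, and needs only two steps afterwards.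

**Alternative 2:** Ring A built by a [3+3] annulation. The cuts are the C4–C5 and C1–C2 bonds of ring A. The silyl enol ether A3 (a 1-aryloxy-2-silyloxypropene carried by the ring B lactone) adds through its oxygen-bearing carbon to the terminal carbon of ynone A4 (carried by the other lactone) under TiCl4; base then closes the ring by aldol condensation and aromatisation to the ring A phenol A5. O-Methylation and hydrogenolysis would follow.
- Merits: late and fully convergent; the diaryl ether oxygen is installed by a simple phenol alkylation, so no hindered aryl–oxygen coupling is needed, and the arene substitution pattern is unambiguous. For analogues with two different halves this is the better design.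
- Weak points: A3 and A4 are both complete enantiopure trans-lactones, so the same dimethoxybenzyl lactone core must be made twice with different C3 side chains, which discards the hidden two-fold character of the target. Enolisation must go toward the OCH2 side of the ketone and not toward the lactone α-position. TiCl4 threatens the benzyl ether and the lactones. The terminal ynone is prone to polymerisation and 1,2-addition. The annulation itself is unproven on this substrate type, and an extra methylation follows.
- Comparison: the chosen plan forms the diaryl ether by a known substitution at the start and is much shorter. Against the convergence of A5 it has only its brevity and the fact that every step is of a known type.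

**Alternative 3:** Desymmetrising oxetane opening. The cut is the O1–C5 bond of each lactone. Under (R)- or (S)-3,3′-bis(2,4,6-triisopropylphenyl)-1,1′-binaphthyl-2,2′-diyl hydrogen phosphate, each oxetan-3-ylmalonic acid unit of the achiral tetra-acid A6 opens its oxetane by attack of a carboxyl oxygen on one enantiotopic CH2, closing both lactones to give the bis(3-carboxy-4-hydroxymethyl lactone) A7.
- Merits: the precursor is achiral, the asymmetric step is catalytic, both rings close in the key step, and two independent catalytic events raise the enantiomeric purity of the homochiral product statistically. In these respects it is better than a chiral-pool route.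
- Weak points: A7 carries CH2OH at C4 where the target has a 3,4-dimethoxybenzyl group. Each hydroxymethyl group must be activated and coupled to an aryl nucleophile at a carbon next to a quaternary centre, twice, in the presence of free acids or after further protection. The mismatched events give a diastereomer that is lost and may be hard to remove. A6 still requires dibromide 11 and a double malonate alkylation, so the fragile intermediate is not avoided.
- Comparison: the chosen plan brings in the aryl group in the very step that creates the enolate, so nothing has to be attached to C4 afterwards. It pays for this by depending on the optical purity of 2.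

Key step: step 7

## Route

**Step 1**
Reactants: 1 diethyl malonate; 2 (S)-epichlorohydrin
Product: 5 ethyl (1R,5S)-2-oxo-3-oxabicyclo[3.1.0]hexane-1-carboxylate, via diethyl (S)-2-(oxiran-2-ylmethyl)malonate 3 (not isolated), via diethyl (S)-2-(hydroxymethyl)cyclopropane-1,1-dicarboxylate 4 (not isolated)
Conditions: NaOEt, EtOH, 0 °C → reflux
Reagents that add atoms: none
Why: Known malonate–epichlorohydrin cyclopropanation–lactonisation: the malonate anion opens the epoxide at its CH2 end, the alkoxide displaces chloride to give 3, a second deprotonation opens the new epoxide at the stereogenic carbon (3-exo-tet, inversion) to give 4, and the alkoxide lactonises onto the cis ester. The (S)-centre of 2 thereby becomes C5 (S), and the obligatory cis fusion fixes C1 (R). Direct displacement of chloride would lead to the enantiomer, so the optical purity of 5 should be checked before use.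

**Step 2**
Reactants: 6 5-hydroxyvanillin (3,4-dihydroxy-5-methoxybenzaldehyde)
Product: 7 4-(benzyloxy)-3-hydroxy-5-methoxybenzaldehyde
Conditions: BnBr (1.05 equiv), NaHCO3, DMF, 40 °C
Reagents that add atoms: benzyl bromide, BrCc1ccccc1
Why: Regioselective Williamson etherification: the 4-OH para to the formyl group is the most acidic and the only one ionised by NaHCO3, so monobenzylation at O4 is expected, as is established for 3,4-dihydroxybenzaldehydes.

**Step 3**
Reactants: 7 4-(benzyloxy)-3-hydroxy-5-methoxybenzaldehyde; 8 4-fluoro-3-methoxybenzaldehyde
Product: 9 4-(benzyloxy)-3-(4-formyl-2-methoxyphenoxy)-5-methoxybenzaldehyde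
Conditions: K2CO3, DMSO, 110 °C
Reagents that add atoms: none
Why: Nucleophilic aromatic substitution by addition–elimination: the fluoride of 8 is activated by the para formyl group and is displaced by the phenoxide of 7. Neither aldehyde is enolisable, so hot carbonate should be tolerated.

**Step 4**
Reactants: 9 4-(benzyloxy)-3-(4-formyl-2-methoxyphenoxy)-5-methoxybenzaldehyde
Product: 10 [4-(benzyloxy)-3-[4-(hydroxymethyl)-2-methoxyphenoxy]-5-methoxyphenyl]methanol
Conditions: NaBH4, MeOH–THF, 0 °C
Reagents that add atoms: none
Why: Standard NaBH4 reduction of both aryl aldehydes to benzylic alcohols; the benzyl ether and the diaryl ether are inert.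

**Step 5**
Reactants: 10 [4-(benzyloxy)-3-[4-(hydroxymethyl)-2-methoxyphenoxy]-5-methoxyphenyl]methanol
Product: 11 2-(benzyloxy)-5-(bromomethyl)-1-[4-(bromomethyl)-2-methoxyphenoxy]-3-methoxybenzene
Conditions: PBr3, CH2Cl2, 0 °C; used without storage
Reagents that add atoms: phosphorus tribromide, BrP(Br)Br
Why: Conversion of benzylic alcohols into bromides through phosphite esters. Low temperature and short contact time should keep HBr away from the benzyl ether, and the dibromide is taken on directly.

**Step 6**
Reactants: 12 4-bromo-1,2-dimethoxybenzene (4-bromoveratrole)
Product: 13 3,4-dimethoxyphenylmagnesium bromide (THF solution, titrated)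
Conditions: Mg turnings, I2 (cat.), THF, reflux then rt
Reagents that add atoms: magnesium, [Mg]
Why: Grignard formation by insertion of magnesium into the aryl bromide, routine for this bromide. Titration allows step 7 to be run with 5 in slight excess over 13.

**Step 7**
Reactants: 5 ethyl (1R,5S)-2-oxo-3-oxabicyclo[3.1.0]hexane-1-carboxylate (2.5 equiv); 13 3,4-dimethoxyphenylmagnesium bromide (2.4 equiv); 11 2-(benzyloxy)-5-(bromomethyl)-1-[4-(bromomethyl)-2-methoxyphenoxy]-3-methoxybenzene (1 equiv)
Product: 17 O-benzyl bis(3-ethoxycarbonyl lactone) [(3S,4S) at both lactones], via bromomagnesium enolate 14 (not isolated), via ring A monoalkylated bromide 15 (not isolated), via ring B monoalkylated bromide 16 (not isolated)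
Conditions: 5, CuI (10 mol %), THF, −30 °C, slow addition of 13, then 0 °C; then 11, DMPU, Bu4NI (cat.), 0 → 40 °C
Reagents that add atoms: none
Why: Transmetallation of 13 to a catalytic arylcopper species is followed by SN2 attack on the unsubstituted cyclopropane carbon C6 of 5 with cleavage of the C1–C6 bond, the ring strain being released into the chelated enolate 14. The closest known reaction is the copper-catalysed homoconjugate addition of Grignard reagents to this same bicyclic lactone and to cyclopropane-1,1-dicarbonyl compounds, followed by ordinary C-alkylation of the malonate-type enolate. Keeping 5 in slight excess ensures that 13 is consumed before 11 is added, which prevents copper-mediated aryl–benzyl coupling. DMPU then loosens the magnesium chelate so that 14 is C-benzylated at both arms of 11, passing through 15 and 16. No ring is closed, and five molecules are joined by four new C–C bonds. C4 of each lactone is the untouched ring-fusion carbon C5 of 5 and so carries the configuration bought with 2. Each new quaternary C3 centre is set by approach of the benzylic bromide anti to the C4 benzyl group (drawn 3S), and its sense is immaterial because step 8 removes it. The step needs attack at C6 rather than at C5 or a carbonyl, which the double activation of C1, the soft copper nucleophile and the lower substitution of C6 secure; it also needs C- rather than O-alkylation, which the soft benzylic electrophile secures.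

**Step 8**
Reactants: 17 O-benzyl bis(3-ethoxycarbonyl lactone)
Product: 18 O-benzyl ether of the target [(3S,4S) at both lactones]
Conditions: LiCl, H2O, DMSO, 150 °C; then DBU, PhMe, 80 °C
Reagents that add atoms: none
Why: Krapcho dealkoxycarbonylation: chloride dealkylates each ethyl ester by SN2 attack at the ethyl group, the carboxylates lose CO2, and the lactone enolates are protonated by water. C3 is then the only epimerisable centre, and DBU equilibrates it to the more stable 3,4-trans arrangement dictated by fixed (S)-C4, which gives (3S,4S) in both lactones.

**Step 9**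
Reactants: 18 O-benzyl ether of the target
Product: 19 target, (3S,4S)-4-(3,4-dimethoxybenzyl)-3-{4-[5-{[(3S,4S)-4-(3,4-dimethoxybenzyl)-2-oxotetrahydrofuran-3-yl]methyl}-2-hydroxy-3-methoxyphenoxy]-3-methoxybenzyl}dihydrofuran-2(3H)-one
Conditions: H2 (1 atm), Pd/C, EtOAc–EtOH, rt
Reagents that add atoms: none
Why: Hydrogenolysis of the aryl benzyl ether over Pd/C; the lactones, the aryl methyl ethers, the diaryl ether and the benzylic C–C bonds are not affected, and no stereocentre is touched.

## Compound list

1 | diethyl malonate | CCOC(=O)CC(=O)OCC | starting material
2 | (S)-epichlorohydrin | ClC[C@@H]1CO1 | starting material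
3 | diethyl (S)-2-(oxiran-2-ylmethyl)malonate | CCOC(=O)C(C[C@H]1CO1)C(=O)OCC | intermediate (not isolated)
4 | diethyl (S)-2-(hydroxymethyl)cyclopropane-1,1-dicarboxylate | CCOC(=O)C1(C(=O)OCC)C[C@@H]1CO | intermediate (not isolated)
5 | ethyl (1R,5S)-2-oxo-3-oxabicyclo[3.1.0]hexane-1-carboxylate | CCOC(=O)[C@@]12C[C@@H]1COC2=O | intermediate
6 | 5-hydroxyvanillin (3,4-dihydroxy-5-methoxybenzaldehyde) | O=Cc1cc(O)c(O)c(OC)c1 | starting material
7 | 4-(benzyloxy)-3-hydroxy-5-methoxybenzaldehyde | O=Cc1cc(O)c(OCc2ccccc2)c(OC)c1 | intermediate
8 | 4-fluoro-3-methoxybenzaldehyde | O=Cc1ccc(F)c(OC)c1 | starting material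
9 | 4-(benzyloxy)-3-(4-formyl-2-methoxyphenoxy)-5-methoxybenzaldehyde | O=Cc1ccc(Oc2cc(C=O)cc(OC)c2OCc2ccccc2)c(OC)c1 | intermediate
10 | [4-(benzyloxy)-3-[4-(hydroxymethyl)-2-methoxyphenoxy]-5-methoxyphenyl]methanol | OCc1ccc(Oc2cc(CO)cc(OC)c2OCc2ccccc2)c(OC)c1 | intermediate
11 | 2-(benzyloxy)-5-(bromomethyl)-1-[4-(bromomethyl)-2-methoxyphenoxy]-3-methoxybenzene | BrCc1ccc(Oc2cc(CBr)cc(OC)c2OCc2ccccc2)c(OC)c1 | intermediate
12 | 4-bromo-1,2-dimethoxybenzene | COc1ccc(Br)cc1OC | starting material
13 | 3,4-dimethoxyphenylmagnesium bromide | COc1ccc([Mg]Br)cc1OC | intermediate
14 | bromomagnesium enolate of ethyl (4S)-4-(3,4-dimethoxybenzyl)-2-oxotetrahydrofuran-3-carboxylate | CCOC(=O)C1=C(O[Mg]Br)OC[C@H]1Cc1ccc(OC)c(OC)c1 | intermediate (not isolated)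
15 | ethyl (3S,4S)-3-{4-[2-(benzyloxy)-5-(bromomethyl)-3-methoxyphenoxy]-3-methoxybenzyl}-4-(3,4-dimethoxybenzyl)-2-oxotetrahydrofuran-3-carboxylate (ring A arm alkylated) | COc1ccc(C[C@@H]2COC(=O)[C@@]2(C(=O)OCC)Cc2ccc(Oc3cc(CBr)cc(OC)c3OCc3ccccc3)c(OC)c2)cc1OC | intermediate (not isolated)
16 | ethyl (3S,4S)-3-{4-(benzyloxy)-3-[4-(bromomethyl)-2-methoxyphenoxy]-5-methoxybenzyl}-4-(3,4-dimethoxybenzyl)-2-oxotetrahydrofuran-3-carboxylate (ring B arm alkylated) | BrCc1ccc(Oc2cc(C[C@]3(C(=O)OCC)C(=O)OC[C@H]3Cc3ccc(OC)c(OC)c3)cc(OC)c2OCc2ccccc2)c(OC)c1 | intermediate (not isolated)
17 | ethyl (3S,4S)-3-{4-[2-(benzyloxy)-5-{[(3S,4S)-4-(3,4-dimethoxybenzyl)-3-(ethoxycarbonyl)-2-oxotetrahydrofuran-3-yl]methyl}-3-methoxyphenoxy]-3-methoxybenzyl}-4-(3,4-dimethoxybenzyl)-2-oxotetrahydrofuran-3-carboxylate | COc1ccc(C[C@@H]2COC(=O)[C@@]2(C(=O)OCC)Cc2ccc(Oc3cc(C[C@]4(C(=O)OCC)C(=O)OC[C@H]4Cc4ccc(OC)c(OC)c4)cc(OC)c3OCc3ccccc3)c(OC)c2)cc1OC | intermediate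
18 | (3S,4S)-3-{4-[2-(benzyloxy)-5-{[(3S,4S)-4-(3,4-dimethoxybenzyl)-2-oxotetrahydrofuran-3-yl]methyl}-3-methoxyphenoxy]-3-methoxybenzyl}-4-(3,4-dimethoxybenzyl)dihydrofuran-2(3H)-one | COc1ccc(C[C@@H]2COC(=O)[C@H]2Cc2ccc(Oc3cc(C[C@@H]4C(=O)OC[C@H]4Cc4ccc(OC)c(OC)c4)cc(OC)c3OCc3ccccc3)c(OC)c2)cc1OC | intermediate
19 | (3S,4S)-4-(3,4-dimethoxybenzyl)-3-{4-[5-{[(3S,4S)-4-(3,4-dimethoxybenzyl)-2-oxotetrahydrofuran-3-yl]methyl}-2-hydroxy-3-methoxyphenoxy]-3-methoxybenzyl}dihydrofuran-2(3H)-one | COc1ccc(C[C@@H]2COC(=O)[C@H]2Cc2ccc(Oc3cc(C[C@@H]4C(=O)OC[C@H]4Cc4ccc(OC)c(OC)c4)cc(OC)c3O)c(OC)c2)cc1OC | target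

## Step count and least certain steps

Total: 9 steps. Longest linear sequence: 7 steps (6 → 7 → 9 → 10 → 11 → 17 → 18 → 19).

**Step 7 (key step).** The chelated magnesium enolate may be benzylated too slowly, so that the reaction stalls after the first arm. Residual Grignard reagent may also be coupled with the benzylic bromide under copper catalysis if the titre is misjudged. The fallback separates the two events. It sets out from 5 and 13: the opening is run as before and quenched with dilute HCl to isolate ethyl (4S)-4-(3,4-dimethoxybenzyl)-2-oxotetrahydrofuran-3-carboxylate F1 (C3 epimers). F1 (2.3 equiv) is then alkylated with 11 under Cs2CO3 in DMF at room temperature, a classical malonate alkylation through the free caesium enolate. The fallback comes back to the route at 17.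

**Step 8.** Dealkylation of two hindered ethyl esters at quaternary centres may be slow, and at the temperature then needed chloride may begin to demethylate aryl methyl ethers; equilibration at C3 may also be incomplete. The fallback sets out from 17. LiOH in aqueous THF hydrolyses both ethyl esters (the lactones open as well), and acidification with HCl recloses the lactones to give the bis(3-carboxylic acid) F2. F2 loses CO2 on heating in toluene at 110 °C, and the same DBU equilibration follows. The fallback comes back at 18.

**Step 3.** The phenoxide of 7 is flanked by the benzyloxy group and the fluoride of 8 is somewhat deactivated by its ortho methoxy group, so substitution may be slow and the aldehydes may degrade on prolonged heating with base. The fallback sets out from 7 and replaces addition–elimination by a copper-catalysed Ullmann ether coupling with commercial 4-bromo-3-methoxybenzaldehyde (CuI, picolinic acid, K3PO4, DMSO, 90 °C). It comes back at 9 and makes no new compound (F0).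

**Step 5.** The bis(benzylic bromide) may be lost by solvolysis or by self-alkylation of its electron-rich rings during work-up, and HBr may cleave the benzyl ether. The fallback sets out from 10: SOCl2 in CH2Cl2 gives the more robust bis(chloromethyl) compound, 2-(benzyloxy)-5-(chloromethyl)-1-[4-(chloromethyl)-2-methoxyphenoxy]-3-methoxybenzene F3. F3 is used in step 7 in place of 11 with NaI added for halide exchange in the flask, and the fallback comes back at 17.

## Further compounds

F1 | step 7 | ethyl (4S)-4-(3,4-dimethoxybenzyl)-2-oxotetrahydrofuran-3-carboxylate (C3 epimers) | CCOC(=O)C1C(=O)OC[C@H]1Cc1ccc(OC)c(OC)c1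
F2 | step 8 | (3S,4S)-3-{4-[2-(benzyloxy)-5-{[(3S,4S)-3-carboxy-4-(3,4-dimethoxybenzyl)-2-oxotetrahydrofuran-3-yl]methyl}-3-methoxyphenoxy]-3-methoxybenzyl}-4-(3,4-dimethoxybenzyl)-2-oxotetrahydrofuran-3-carboxylic acid | COc1ccc(C[C@@H]2COC(=O)[C@@]2(C(=O)O)Cc2ccc(Oc3cc(C[C@]4(C(=O)O)C(=O)OC[C@H]4Cc4ccc(OC)c(OC)c4)cc(OC)c3OCc3ccccc3)c(OC)c2)cc1OC
F0 | step 3 | none | none
F3 | step 5 | 2-(benzyloxy)-5-(chloromethyl)-1-[4-(chloromethyl)-2-methoxyphenoxy]-3-methoxybenzene | ClCc1ccc(Oc2cc(CCl)cc(OC)c2OCc2ccccc2)c(OC)c1
A1 | alternative 1 | bis(tributylstannylmethyl) ether of the (R,R)-bis[(Z)-allylic] diol, ring B phenol as benzyl ether | CCCC[Sn](CCCC)(CCCC)CO[C@H](/C=C\Cc1ccc(OC)c(OC)c1)c1ccc(Oc2cc([C@H](OC[Sn](CCCC)(CCCC)CCCC)/C=C\Cc3ccc(OC)c(OC)c3)cc(OC)c2OCc2ccccc2)c(OC)c1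
A2 | alternative 1 | bis(homoallylic alcohol) with (E)-styrenes, ring B phenol as benzyl ether | COc1ccc(C[C@H](CO)/C=C/c2ccc(Oc3cc(/C=C/[C@@H](CO)Cc4ccc(OC)c(OC)c4)cc(OC)c3OCc3ccccc3)c(OC)c2)cc1OC
A3 | alternative 2 | (3S,4S)-3-[4-(benzyloxy)-3-methoxy-5-{[2-(trimethylsilyloxy)prop-1-en-1-yl]oxy}benzyl]-4-(3,4-dimethoxybenzyl)dihydrofuran-2(3H)-one | CC(O[Si](C)(C)C)=COc1cc(C[C@@H]2C(=O)OC[C@H]2Cc2ccc(OC)c(OC)c2)cc(OC)c1OCc1ccccc1
A4 | alternative 2 | (3S,4S)-4-(3,4-dimethoxybenzyl)-3-(2-oxobut-3-yn-1-yl)dihydrofuran-2(3H)-one | COc1ccc(C[C@@H]2COC(=O)[C@H]2CC(=O)C#C)cc1OC
A5 | alternative 2 | ring A phenol (O-demethyl at C3 of ring A), ring B phenol as benzyl ether | COc1ccc(C[C@@H]2COC(=O)[C@H]2Cc2ccc(Oc3cc(C[C@@H]4C(=O)OC[C@H]4Cc4ccc(OC)c(OC)c4)cc(OC)c3OCc3ccccc3)c(O)c2)cc1OC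
A6 | alternative 3 | 2-{4-[2-(benzyloxy)-5-[2,2-dicarboxy-2-(oxetan-3-yl)ethyl]-3-methoxyphenoxy]-3-methoxybenzyl}-2-(oxetan-3-yl)malonic acid | OC(=O)C(Cc1ccc(Oc2cc(CC(C(=O)O)(C(=O)O)C3COC3)cc(OC)c2OCc2ccccc2)c(OC)c1)(C(=O)O)C1COC1
A7 | alternative 3 | bis(3-carboxy-4-hydroxymethyl lactone), one C3 diastereomer drawn, ring B phenol as benzyl ether | OC[C@@H]1COC(=O)[C@@]1(C(=O)O)Cc1ccc(Oc2cc(C[C@]3(C(=O)O)C(=O)OC[C@H]3CO)cc(OC)c2OCc2ccccc2)c(OC)c1
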